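**Retrosynthetic overview**
1. Rings A and B, with C5, C9 and C10, are taken intact from (+)-sclareolide 1; no ring is formed in the route.
2. Key disconnection C12–C13: primary iodide 6 (C12 electrophile, made from 1) plus lithio species 11, the sparteine-bound anion of crotyl carbamate 10. This is a chiral homoenolate (d3) equivalent of butanal, and the alkylation sets C13.
3. Enecarbamate 12 is unmasked and reduced to alcohol 16, which carries the C15 oxygen.
4. Late ring-B adjustment: the 8(17)-ene becomes the 7-en-17-al 20 (singlet-oxygen ene reaction and Kornblum–DeLaMare elimination, with O-acetylation in the same pot), then oxidation gives acid 21.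

Labdane numbering is used throughout: side chain C11–C16 (C16 is the methyl on C13), C17 on C8, C20 on C10. All compounds belong to the normal series of 1 (H-5α, H-9α, CH3-10β).

Assumption: in step 6 (−)-sparteine is taken to give the 13S series, by analogy with γ-alkylations of this reagent class; this sense of induction is not established for the crotyl case, and if the first run shows 13R, (+)-sparteine is used in its place.

**Step 1**
Reactants: 1 (+)-sclareolide
Product: 3 methyl 8α-hydroxy-13,14,15,16-tetranorlabdan-12-oate, via potassium carboxylate 2 (not isolated)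
Conditions: KOH, MeOH–H2O, reflux; evaporate; MeI, DMF, rt
Reagents that add atoms: potassium hydroxide [K+].[OH-]; iodomethane CI
Why: Saponification of the γ-lactone followed by SN2 O-methylation of the carboxylate gives the hydroxy ester under basic conditions that do not relactonise, and no stereocentre is touched.

**Step 2**
Reactants: 3 methyl 8α-hydroxy-13,14,15,16-tetranorlabdan-12-oate
Product: 4 methyl 13,14,15,16-tetranorlabd-8(17)-en-12-oate
Conditions: SOCl2, pyridine, CH2Cl2, −78 °C
Reagents that add atoms: none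
Why: E2 dehydration through the chlorosulfite; the 8α-oxygen is equatorial, so only hydrogens of the C17 methyl can become anti-periplanar and the exocyclic alkene is favoured over the ring alkenes.

**Step 3**
Reactants: 4 methyl 13,14,15,16-tetranorlabd-8(17)-en-12-oate
Product: 5 13,14,15,16-tetranorlabd-8(17)-en-12-ol
Conditions: LiAlH4, THF, 0 °C
Reagents that add atoms: none
Why: Hydride reduction of the ester to the primary alcohol; the isolated alkene is inert.

**Step 4**
Reactants: 5 13,14,15,16-tetranorlabd-8(17)-en-12-ol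
Product: 6 12-iodo-13,14,15,16-tetranorlabd-8(17)-ene
Conditions: PPh3, I2, imidazole, CH2Cl2, 0 °C to rt (phosphine–iodine adduct formed before 5 is added)
Reagents that add atoms: iodine II
Why: Appel iodination (alkoxyphosphonium, SN2 by iodide) of an unhindered primary alcohol; pre-forming the adduct leaves no free iodine to attack the alkene.

**Step 5**
Reactants: 7 tert-butyl (4-methoxyphenyl)carbamate; 8 (E)-1-bromobut-2-ene (E ≥ 95%)
Product: 10 tert-butyl N-[(E)-but-2-en-1-yl]-N-(4-methoxyphenyl)carbamate, via sodium carbamate salt 9 (not isolated)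
Conditions: NaH, DMF, 0 °C; then 8, 0 °C to rt
Reagents that add atoms: none
Why: SN2 N-alkylation of the sodium carbamate by the primary allylic bromide, with the E geometry carried over.

**Step 6 (key step)**
Reactants: 6 12-iodo-13,14,15,16-tetranorlabd-8(17)-ene; 10 tert-butyl N-[(E)-but-2-en-1-yl]-N-(4-methoxyphenyl)carbamate
Product: 12 tert-butyl N-(4-methoxyphenyl)-N-[(13S,14Z)-labda-8(17),14-dien-15-yl]carbamate, via lithiated carbamate 11 (not isolated)
Conditions: 10 (1.3 equiv), n-BuLi, (−)-sparteine, toluene, −78 °C, 2 h; then 6, −78 to −40 °C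
Reagents that add atoms: none
Why: Asymmetric homoenolate alkylation (Beak-type sparteine-mediated lithiation–substitution), in which the configurationally stable sparteine-bound allyllithium 11, whose γ-carbon is the nucleophilic β-carbon of a masked butanal, attacks the primary iodide anti to lithium, so that C12–C13 is formed and C13 (S) is set under reagent control.

**Step 7**
Reactants: 12 tert-butyl N-(4-methoxyphenyl)-N-[(13S,14Z)-labda-8(17),14-dien-15-yl]carbamate
Product: 16 (13S)-labd-8(17)-en-15-ol, via silyl carbamate 13 (not isolated), via N-aryl imine 14 (not isolated), via aldehyde 15 (not isolated)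
Conditions: Me3SiOTf, 2,6-lutidine, CH2Cl2, 0 °C; MeOH; citrate buffer pH 4, Et2O–H2O, rt, separate; then NaBH4, MeOH, 0 °C
Reagents that add atoms: water O
Why: Buffered silyl-triflate cleavage of the N-Boc group gives the N-aryl enamine/imine, which hydrolyses at pH 4 without protonating the acid-labile 8(17)-alkene, and borohydride reduction of the freed aldehyde gives the alcohol; C13 is β to the carbonyl and cannot epimerise.

**Step 8**
Reactants: 16 (13S)-labd-8(17)-en-15-ol
Product: 20 (13S)-17-oxolabd-7-en-15-yl acetate, via acetate 17 (not isolated), via allylic hydroperoxide 18 (not isolated), via peracetate 19 (not isolated)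
Conditions: O2, 5,10,15,20-tetraphenylporphyrin (cat.), white LED, Ac2O, pyridine, 4-(dimethylamino)pyridine (cat.), CH2Cl2, 0 °C to rt
Reagents that add atoms: acetic anhydride CC(=O)OC(C)=O; oxygen O=O
Why: After O-acetylation, a Schenck ene reaction of singlet oxygen on the open α-face puts oxygen on C17 and moves the alkene to C7=C8 by removing axial H-7α, and Kornblum–DeLaMare-type elimination of the peracetate formed in situ gives the enal before the new alkene can be oxygenated again.

**Step 9**
Reactants: 20 (13S)-17-oxolabd-7-en-15-yl acetate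
Product: 21 (13S)-15-acetoxylabd-7-en-17-oic acid (CNP0412535.1)
Conditions: NaClO2, NaH2PO4, 2-methyl-2-butene, t-BuOH–H2O, rt
Reagents that add atoms: sodium chlorite [Na+].[O-]Cl=O
Why: Pinnick oxidation of the enal to the conjugated acid at about pH 4, which leaves the acetate and all stereocentres untouched.

**Compound list**
1 | (+)-sclareolide | O=C1C[C@H]2[C@](C)(O1)CC[C@H]3C(C)(C)CCC[C@]23C | starting material
2 | potassium 8α-hydroxy-13,14,15,16-tetranorlabdan-12-oate | [K+].[O-]C(=O)C[C@H]1[C@](C)(O)CC[C@H]2C(C)(C)CCC[C@]12C | intermediate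
3 | methyl 8α-hydroxy-13,14,15,16-tetranorlabdan-12-oate | COC(=O)C[C@H]1[C@](C)(O)CC[C@H]2C(C)(C)CCC[C@]12C | intermediate
4 | methyl 13,14,15,16-tetranorlabd-8(17)-en-12-oate | COC(=O)C[C@H]1C(=C)CC[C@H]2C(C)(C)CCC[C@]12C | intermediate
5 | 13,14,15,16-tetranorlabd-8(17)-en-12-ol | OCC[C@H]1C(=C)CC[C@H]2C(C)(C)CCC[C@]12C | intermediate
6 | 12-iodo-13,14,15,16-tetranorlabd-8(17)-ene | ICC[C@H]1C(=C)CC[C@H]2C(C)(C)CCC[C@]12C | intermediate
7 | tert-butyl (4-methoxyphenyl)carbamate | COc1ccc(NC(=O)OC(C)(C)C)cc1 | starting material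
8 | (E)-1-bromobut-2-ene | C/C=C/CBr | starting material
9 | sodium salt of 7 | COc1ccc([N-]C(=O)OC(C)(C)C)cc1.[Na+] | intermediate
10 | tert-butyl N-[(E)-but-2-en-1-yl]-N-(4-methoxyphenyl)carbamate | C/C=C/CN(C(=O)OC(C)(C)C)c1ccc(OC)cc1 | intermediate
11 | (−)-sparteine-bound 1-lithio derivative of 10 (allyllithium, diamine not drawn) | C/C=C/[CH-]N(C(=O)OC(C)(C)C)c1ccc(OC)cc1.[Li+] | intermediate
12 | tert-butyl N-(4-methoxyphenyl)-N-[(13S,14Z)-labda-8(17),14-dien-15-yl]carbamate | COc1ccc(cc1)N(C(=O)OC(C)(C)C)/C=C\[C@@H](C)CC[C@H]1C(=C)CC[C@H]2C(C)(C)CCC[C@]12C | intermediate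
13 | trimethylsilyl N-(4-methoxyphenyl)-N-[(13S,14Z)-labda-8(17),14-dien-15-yl]carbamate | COc1ccc(cc1)N(C(=O)O[Si](C)(C)C)/C=C\[C@@H](C)CC[C@H]1C(=C)CC[C@H]2C(C)(C)CCC[C@]12C | intermediate
14 | (13S,E)-N-(4-methoxyphenyl)labd-8(17)-en-15-imine | COc1ccc(cc1)/N=C/C[C@@H](C)CC[C@H]1C(=C)CC[C@H]2C(C)(C)CCC[C@]12C | intermediate
15 | (13S)-labd-8(17)-en-15-al | O=CC[C@@H](C)CC[C@H]1C(=C)CC[C@H]2C(C)(C)CCC[C@]12C | intermediate
16 | (13S)-labd-8(17)-en-15-ol | OCC[C@@H](C)CC[C@H]1C(=C)CC[C@H]2C(C)(C)CCC[C@]12C | intermediate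
17 | (13S)-labd-8(17)-en-15-yl acetate | CC(=O)OCC[C@@H](C)CC[C@H]1C(=C)CC[C@H]2C(C)(C)CCC[C@]12C | intermediate
18 | (13S)-17-hydroperoxylabd-7-en-15-yl acetate | CC(=O)OCC[C@@H](C)CC[C@H]1C(COO)=CC[C@H]2C(C)(C)CCC[C@]12C | intermediate
19 | (13S)-17-(acetylperoxy)labd-7-en-15-yl acetate | CC(=O)OCC[C@@H](C)CC[C@H]1C(COOC(C)=O)=CC[C@H]2C(C)(C)CCC[C@]12C | intermediate
20 | (13S)-17-oxolabd-7-en-15-yl acetate | CC(=O)OCC[C@@H](C)CC[C@H]1C(C=O)=CC[C@H]2C(C)(C)CCC[C@]12C | intermediate
21 | (13S)-15-acetoxylabd-7-en-17-oic acid | CC(=O)OCC[C@@H](C)CC[C@H]1C(C(=O)O)=CC[C@H]2C(C)(C)CCC[C@]12C | target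

**Totals**
Total step count: 9. Longest linear sequence: 8 (steps 1–4 and 6–9, from 1).

**Three steps most likely to fail**

Step 6. The risks are γ- versus α-attack, the level and sense of induction with a methyl-substituted (rather than aryl- or cyclohexyl-substituted) allylamine, and a sluggish unactivated iodide. The fallback sets out from 6 and comes back at 16; it keeps the polarity reversal but moves it onto C12 as a nitronate, an acyl-anion-type d1 reagent. Iodide 6 with NaNO2 and phloroglucinol in DMF gives 12-nitro-13,14,15,16-tetranorlabd-8(17)-ene F1. Iminium-catalysed Michael addition of F1 to (E)-crotonaldehyde follows, with (S)-2-[diphenyl(trimethylsilyloxy)methyl]pyrrolidine and benzoic acid in MeOH. The usual shielding model predicts the required C13 configuration, and the product is (13R)-12-nitrolabd-8(17)-en-15-al F2, a mixture of 12-epimers. C13 has the same spatial arrangement as in 16; the descriptor changes only because the nitro group raises the priority of C12. NaBH4 gives (13R)-12-nitrolabd-8(17)-en-15-ol F3, and radical denitration with Bu3SnH and 2,2′-azobis(2-methylpropionitrile) in refluxing toluene returns 16.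

Step 7. The masked aldehyde must be released next to an exocyclic alkene that isomerises in protic acid, and the enecarbamate is only weakly basic. The fallback sets out from 3 and comes back at 17; it keeps ring B as a protected tertiary alcohol until after the unmasking, so that ordinary aqueous acid can be used.
- 3 with Et3SiOTf and 2,6-lutidine gives methyl 8α-(triethylsilyloxy)-13,14,15,16-tetranorlabdan-12-oate F4.
- LiAlH4 gives 8α-(triethylsilyloxy)-13,14,15,16-tetranorlabdan-12-ol F5.
- PPh3, I2 and imidazole give 12-iodo-8α-(triethylsilyloxy)-13,14,15,16-tetranorlabdane F6; the silyl ether prevents closure to the cyclic ether.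
- Alkylation of 11 under the conditions of step 6 gives tert-butyl N-(4-methoxyphenyl)-N-[(13S,14Z)-8α-(triethylsilyloxy)labd-14-en-15-yl]carbamate F7.
- 3 M HCl in THF cleaves both the enecarbamate and the silyl ether to give (13S)-8α-hydroxylabdan-15-al F8, which NaBH4 reduces in the same flask to (13S)-labdane-8α,15-diol F9.
- Ac2O and pyridine acetylate only the primary hydroxyl to give (13S)-8α-hydroxylabdan-15-yl acetate F10.
- SOCl2 and pyridine at −78 °C, as in step 2, give 17, which is then isolated and taken through the oxygenation of step 8.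

Step 8. Abstraction of H-9 instead of H-7 would give the 8(9)-enal, and 1,1-disubstituted alkenes react slowly with singlet oxygen. The fallback sets out from 16 and comes back at 20, replacing the ene reaction by epoxide chemistry. mCPBA with NaHCO3 in CH2Cl2 attacks the α-face and gives (13S)-8α,17-epoxylabdan-15-ol F11. Al(OiPr)3 in refluxing toluene isomerises the epoxide to (13S)-labd-7-ene-15,17-diol F12, the bulky aluminium alkoxide removing the accessible H-7 rather than the shielded H-9. MnO2 oxidises only the allylic alcohol to (13S)-15-hydroxylabd-7-en-17-al F13, and Ac2O with pyridine gives 20.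

**Further compounds**
F1 | step 6 | 12-nitro-13,14,15,16-tetranorlabd-8(17)-ene | [O-][N+](=O)CC[C@H]1C(=C)CC[C@H]2C(C)(C)CCC[C@]12C
F2 | step 6 | (13R)-12-nitrolabd-8(17)-en-15-al (12-epimers, C12 unassigned) | O=CC[C@@H](C)C([N+](=O)[O-])C[C@H]1C(=C)CC[C@H]2C(C)(C)CCC[C@]12C
F3 | step 6 | (13R)-12-nitrolabd-8(17)-en-15-ol (12-epimers, C12 unassigned) | OCC[C@@H](C)C([N+](=O)[O-])C[C@H]1C(=C)CC[C@H]2C(C)(C)CCC[C@]12C
F4 | step 7 | methyl 8α-(triethylsilyloxy)-13,14,15,16-tetranorlabdan-12-oate | COC(=O)C[C@H]1[C@](C)(O[Si](CC)(CC)CC)CC[C@H]2C(C)(C)CCC[C@]12C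
F5 | step 7 | 8α-(triethylsilyloxy)-13,14,15,16-tetranorlabdan-12-ol | OCC[C@H]1[C@](C)(O[Si](CC)(CC)CC)CC[C@H]2C(C)(C)CCC[C@]12C
F6 | step 7 | 12-iodo-8α-(triethylsilyloxy)-13,14,15,16-tetranorlabdane | ICC[C@H]1[C@](C)(O[Si](CC)(CC)CC)CC[C@H]2C(C)(C)CCC[C@]12C
F7 | step 7 | tert-butyl N-(4-methoxyphenyl)-N-[(13S,14Z)-8α-(triethylsilyloxy)labd-14-en-15-yl]carbamate | COc1ccc(cc1)N(C(=O)OC(C)(C)C)/C=C\[C@@H](C)CC[C@H]1[C@](C)(O[Si](CC)(CC)CC)CC[C@H]2C(C)(C)CCC[C@]12C
F8 | step 7 | (13S)-8α-hydroxylabdan-15-al | O=CC[C@@H](C)CC[C@H]1[C@](C)(O)CC[C@H]2C(C)(C)CCC[C@]12C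
F9 | step 7 | (13S)-labdane-8α,15-diol | OCC[C@@H](C)CC[C@H]1[C@](C)(O)CC[C@H]2C(C)(C)CCC[C@]12C
F10 | step 7 | (13S)-8α-hydroxylabdan-15-yl acetate | CC(=O)OCC[C@@H](C)CC[C@H]1[C@](C)(O)CC[C@H]2C(C)(C)CCC[C@]12C
F11 | step 8 | (13S)-8α,17-epoxylabdan-15-ol | OCC[C@@H](C)CC[C@H]1[C@@]2(CO2)CC[C@H]3C(C)(C)CCC[C@]13C
F12 | step 8 | (13S)-labd-7-ene-15,17-diol | OCC[C@@H](C)CC[C@H]1C(CO)=CC[C@H]2C(C)(C)CCC[C@]12C
F13 | step 8 | (13S)-15-hydroxylabd-7-en-17-al | OCC[C@@H](C)CC[C@H]1C(C=O)=CC[C@H]2C(C)(C)CCC[C@]12C
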